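**Plan**
1. Germacrane numbering is used throughout: ring C1–C10, isopropenyl C11 on C7, C14 on C10, C15 on C4; O3, O8 and O9 carry the esters.
2. Retrosynthesis: remove the O9 acetate and the O3/O8 angelates, open both epoxides to the (1(10)Z,4E)-diene, cut the ring bond C3–C4 back to an acyclic ynal, then cut C7–C8 (aldol) and C10=C1 (Wittig).
3. Enabling feature: the C3 carbinol next to the C4(CH3)–C5 trans-epoxide is an epoxidised (E)-2-methylallylic alcohol inside the ten-membered ring, so a C4≡C5 methyl alkyne plus a C3 aldehyde can give the ring, the E olefin and O3 in one reductive coupling.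
4. Forward: the Z olefin C10=C1 comes from a Wittig reaction on a glycerate-derived α-alkoxy methyl ketone; a syn-aldol joins C7–C8; the C11 imide carbonyl becomes the isopropenyl group; the ring is then closed at C3–C4; epoxidations and acylations finish the route.
5. Stereochemistry: C9 from (S)-glycerate; C7 and C8 from the oxazolidinone auxiliary (matched with C9); C3 from a CBS reduction of the macrocyclic enone; C4/C5 and C1/C10 from hydroxyl-directed peracid epoxidations.
6. Helpers: TBS on O8 and PMB on O9 are removed in that order so that O3/O8 receive angelate and O9 receives acetate last; the C3 alcohol is taken through the ketone to fix its configuration.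

Key step: step 15

Remark: methyl (S)-glycerate 3 is taken as a purchasable chiral-pool ester. The configuration at C3 formed in step 15 cannot be predicted with confidence and is not relied upon; steps 16 and 17 reset it.

**Route**

Step 1
Reactants: 1 (3-bromopropoxy)(tert-butyl)dimethylsilane
Product: 2 [3-(tert-butyldimethylsilyloxy)propyl]triphenylphosphonium bromide
Conditions: PPh3, MeCN, 80 °C
Reagents that add atoms: triphenylphosphine, c1ccc(cc1)P(c1ccccc1)c1ccccc1
Why: Phosphonium salt formation by SN2 alkylation of PPh3 with the primary bromide; the silyl ether is inert under these neutral conditions.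

Step 2
Reactants: 3 methyl (2S)-2,3-dihydroxypropanoate
Product: 4 methyl (4S)-2-(4-methoxyphenyl)-1,3-dioxolane-4-carboxylate (acetal carbon as epimer mixture)
Conditions: 4-MeOC6H4CH(OMe)2, PPTS (cat.), toluene, 80 °C
Reagents that add atoms: 4-methoxybenzaldehyde dimethyl acetal, COc1ccc(C(OC)OC)cc1
Why: Acid-catalysed transacetalisation of the 1,2-diol gives the arylidene acetal; the glycerate stereocenter (future C9) is not touched and the acetal epimers are inconsequential.

Step 3
Reactants: 4 methyl (4S)-2-(4-methoxyphenyl)-1,3-dioxolane-4-carboxylate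
Product: 6 methyl ketone 1-[(4S)-2-(4-methoxyphenyl)-1,3-dioxolan-4-yl]ethan-1-one, via Weinreb amide 5 (not isolated)
Conditions: MeNHOMe·HCl, MeMgBr (5 equiv), THF, −20 to 0 °C
Reagents that add atoms: methylmagnesium bromide, C[Mg]Br; N,O-dimethylhydroxylamine hydrochloride, CNOC.Cl (its atoms appear in 5 only)
Why: One-pot Weinreb amide formation and Grignard addition; the chelated tetrahedral adduct stops the addition at the ketone, and the low temperature should keep the α-alkoxy stereocenter intact.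

Step 4
Reactants: 6 1-[(4S)-2-(4-methoxyphenyl)-1,3-dioxolan-4-yl]ethan-1-one; 2 [3-(tert-butyldimethylsilyloxy)propyl]triphenylphosphonium bromide
Product: 8 (4R)-4-[(2Z)-5-(tert-butyldimethylsilyloxy)pent-2-en-2-yl]-2-(4-methoxyphenyl)-1,3-dioxolane, via phosphonium ylide 7 (not isolated)
Conditions: 2, NaN(SiMe3)2, THF, 0 °C; then 6, −78 °C to rt
Reagents that add atoms: none
Why: Wittig olefination of an α-alkoxy methyl ketone with a non-stabilised ylide, a substrate class that gives the Z trisubstituted olefin (alkoxy-bearing carbon cis to the new chain), which sets the C1=C10 geometry.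

Step 5
Reactants: 8 (4R)-4-[(2Z)-5-(tert-butyldimethylsilyloxy)pent-2-en-2-yl]-2-(4-methoxyphenyl)-1,3-dioxolane
Product: 9 (2R,3Z)-6-(tert-butyldimethylsilyloxy)-2-[(4-methoxybenzyl)oxy]-3-methylhex-3-en-1-ol
Conditions: iBu2AlH, CH2Cl2, −78 to 0 °C
Reagents that add atoms: none
Why: Reductive opening of the 4-methoxybenzylidene acetal; the aluminium hydride binds the less hindered primary oxygen and reduces the oxocarbenium ion, leaving PMB on the secondary oxygen O9 and freeing the primary alcohol.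

Step 6
Reactants: 9 (2R,3Z)-6-(tert-butyldimethylsilyloxy)-2-[(4-methoxybenzyl)oxy]-3-methylhex-3-en-1-ol
Product: 10 (2R,3Z)-6-(tert-butyldimethylsilyloxy)-2-[(4-methoxybenzyl)oxy]-3-methylhex-3-enal
Conditions: Dess–Martin periodinane, NaHCO3, CH2Cl2, 0 °C (used at once)
Reagents that add atoms: none
Why: Buffered Dess–Martin oxidation should give the α-alkoxy aldehyde without epimerisation at C9 or migration of the β,γ-olefin.

Step 7
Reactants: 11 hex-4-ynoic acid; 12 (4S)-4-benzyl-1,3-oxazolidin-2-one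
Product: 14 (4S)-4-benzyl-3-(hex-4-ynoyl)-1,3-oxazolidin-2-one, via mixed pivalic anhydride 13 (not isolated)
Conditions: PivCl, Et3N, THF, −20 °C; then 12, LiCl, rt
Reagents that add atoms: pivaloyl chloride, CC(C)(C)C(=O)Cl (its atoms appear in 13 only)
Why: N-acylation of the oxazolidinone through the mixed anhydride (LiCl-promoted acyl transfer to the less hindered carbonyl).

Step 8
Reactants: 14 (4S)-4-benzyl-3-(hex-4-ynoyl)-1,3-oxazolidin-2-one; 10 (2R,3Z)-6-(tert-butyldimethylsilyloxy)-2-[(4-methoxybenzyl)oxy]-3-methylhex-3-enal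
Product: 16 syn-aldol adduct (4S)-4-benzyl-3-[(2S,3S,4R,5Z)-2-(but-2-yn-1-yl)-8-(tert-butyldimethylsilyloxy)-3-hydroxy-4-[(4-methoxybenzyl)oxy]-5-methyloct-5-enoyl]-1,3-oxazolidin-2-one, via dibutylboron enolate 15 (not isolated)
Conditions: Bu2BOTf, iPr2NEt, CH2Cl2, −78 to 0 °C; 10, −78 to −20 °C; then pH 7 buffer, MeOH, H2O2, 0 °C
Reagents that add atoms: dibutylboron triflate, CCCCB(CCCC)OS(=O)(=O)C(F)(F)F (its atoms appear in 15 only)
Why: Evans syn-aldol reaction; the (Z)-boron enolate reacts through a chair Zimmerman–Traxler transition state on the face away from the benzyl group to set C7 and C8, and the (R)-α-alkoxy aldehyde is the matched partner because (Z)-enolates add to α-alkoxy aldehydes with the 8,9-anti (Cornforth) preference.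

Step 9
Reactants: 16 syn-aldol adduct
Product: 17 (2S,3S,4R,5Z)-2-(but-2-yn-1-yl)-8-(tert-butyldimethylsilyloxy)-3-hydroxy-N-methoxy-4-[(4-methoxybenzyl)oxy]-N,5-dimethyloct-5-enamide
Conditions: MeNHOMe·HCl, AlMe3, CH2Cl2, −10 °C to rt
Reagents that add atoms: N,O-dimethylhydroxylamine hydrochloride, CNOC.Cl
Why: Aluminium-amide transamidation (Weinreb amide formation), assisted by the free β-hydroxyl, cleaves the auxiliary without touching the stereocenters.

Step 10
Reactants: 17 β-hydroxy Weinreb amide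
Product: 18 (2S,3S,4R,5Z)-2-(but-2-yn-1-yl)-3,8-bis(tert-butyldimethylsilyloxy)-N-methoxy-4-[(4-methoxybenzyl)oxy]-N,5-dimethyloct-5-enamide
Conditions: TBSOTf, 2,6-lutidine, CH2Cl2, −78 to 0 °C
Reagents that add atoms: tert-butyldimethylsilyl triflate, CC(C)(C)[Si](C)(C)OS(=O)(=O)C(F)(F)F
Why: Silylation of the secondary alcohol with the silyl triflate protects O8 and blocks retro-aldol and elimination in the next two steps.

Step 11
Reactants: 18 silylated Weinreb amide
Product: 19 (3S,4S,5R,6Z)-3-(but-2-yn-1-yl)-4,9-bis(tert-butyldimethylsilyloxy)-5-[(4-methoxybenzyl)oxy]-6-methylnon-6-en-2-one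
Conditions: MeMgBr, THF, 0 °C
Reagents that add atoms: methylmagnesium bromide, C[Mg]Br
Why: Grignard addition to the Weinreb amide stops at the chelated tetrahedral intermediate and gives the methyl ketone (C11 with its methyl) on work-up.

Step 12
Reactants: 19 methyl ketone
Product: 20 tert-butyl{[(3Z,5R,6S,7R)-6-(tert-butyldimethylsilyloxy)-5-[(4-methoxybenzyl)oxy]-4-methyl-7-(prop-1-en-2-yl)undec-3-en-9-yn-1-yl]oxy}dimethylsilane
Conditions: Ph3PCH3Br, KOtBu, THF, 0 °C to rt
Reagents that add atoms: methyltriphenylphosphonium bromide, C[P+](c1ccccc1)(c1ccccc1)c1ccccc1.[Br-]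
Why: Wittig methylenation turns the C11 ketone into the isopropenyl group; the unhindered ylide should add to the methyl ketone faster than it enolises it, so C7 is kept.

Step 13
Reactants: 20 bis-silyl ether
Product: 21 (3Z,5R,6S,7R)-6-(tert-butyldimethylsilyloxy)-5-[(4-methoxybenzyl)oxy]-4-methyl-7-(prop-1-en-2-yl)undec-3-en-9-yn-1-ol
Conditions: HF·pyridine, pyridine, THF, 0 °C
Reagents that add atoms: none
Why: Selective desilylation; the primary silyl ether is cleaved much faster than the hindered secondary one at O8 under buffered fluoride.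

Step 14
Reactants: 21 primary alcohol
Product: 22 (3Z,5R,6S,7R)-6-(tert-butyldimethylsilyloxy)-5-[(4-methoxybenzyl)oxy]-4-methyl-7-(prop-1-en-2-yl)undec-3-en-9-ynal
Conditions: Dess–Martin periodinane, NaHCO3, CH2Cl2, 0 °C (used at once)
Reagents that add atoms: none
Why: Buffered Dess–Martin oxidation gives the β,γ-unsaturated aldehyde (C3) under neutral conditions that should avoid conjugation of the C1=C10 olefin.

Step 15
Reactants: 22 ynal
Product: 24 macrocyclic allylic alcohol (1(10)Z,4E,7R,8S,9R)-8-O-(tert-butyldimethylsilyl)-9-O-(4-methoxybenzyl)germacra-1(10),4,11-triene-3,8,9-triol (C3 epimer mixture), via triethylsilyl ether 23 (not isolated)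
Conditions: Ni(cod)2 (30 mol %), IMes (1,3-dimesitylimidazol-2-ylidene, 30 mol %), Et3SiH (5 equiv), THF, rt, 22 added over 8 h (final 2 mM); then PPTS, MeOH, 0 °C
Reagents that add atoms: triethylsilane, CC[SiH](CC)CC (its silicon and ethyl groups appear in 23 only; 24 keeps only its hydrogen on C5)
Why: Zerovalent nickel bearing the small carbene IMes binds the C4≡C5 alkyne and the C3 aldehyde and couples them oxidatively to an oxanickelacyclopentene (C3–C4 bond formed, nickel on C5 and O3), Et3SiH then cleaves the Ni–O bond by σ-bond metathesis and C–H reductive elimination at C5 releases the catalyst, so H and C3 add syn across the alkyne and the C4=C5 olefin is E by mechanism. The closest known reaction type is the nickel-catalysed reductive macrocyclisation of ynals to endocyclic (E)-allylic alcohols with silane reductants. The ten-membered carbocycle closes in the 10-endo-dig mode, C–C bond formation at the methyl-bearing alkyne carbon being the regiochemistry favoured by a small ligand because the bulkier tether substituent then sits on the nickel-bound carbon. The step needs this endo regioselectivity over 9-exo closure and ring closure over oligomerisation; the small methyl group on C4, the cis C1=C10 olefin that folds the chain, and slow addition at high dilution are expected to secure them. The new stereocenter C3 is formed under substrate control from C7–C9 through the tether conformation, its sense cannot be predicted and is not relied upon, since steps 16 and 17 converge both epimers to the (3S)-alcohol. In one operation the step delivers the ring, the E olefin that becomes the trans-4,5-epoxide, and the C3 oxygen.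

Step 16
Reactants: 24 macrocyclic allylic alcohol (C3 epimer mixture)
Product: 25 (1(10)Z,4E,7R,8S,9R)-8-(tert-butyldimethylsilyloxy)-9-[(4-methoxybenzyl)oxy]germacra-1(10),4,11-trien-3-one
Conditions: Dess–Martin periodinane, NaHCO3, CH2Cl2, 0 °C
Reagents that add atoms: none
Why: Dess–Martin oxidation of the allylic alcohol converges both C3 epimers to one (E)-enone under neutral conditions that should leave the skipped C1=C10 olefin in place.

Step 17
Reactants: 25 macrocyclic enone
Product: 26 (1(10)Z,4E,3S,7R,8S,9R)-8-O-(tert-butyldimethylsilyl)-9-O-(4-methoxybenzyl)germacra-1(10),4,11-triene-3,8,9-triol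
Conditions: (R)-Me-CBS oxazaborolidine (0.3 equiv), catecholborane, toluene, −78 °C
Reagents that add atoms: none
Why: Corey–Bakshi–Shibata reduction; the ketone binds the oxazaborolidine with the α-methylalkenyl arm (C4) as the large group and the C2 methylene as the small group, so the (R)-catalyst should deliver hydride to give the (3S)-alcohol under reagent control, and catecholborane leaves the olefins alone.

Step 18
Reactants: 26 (3S)-allylic alcohol
Product: 27 (1(10)Z,4E,3S,7R,8S,9R)-9-O-(4-methoxybenzyl)germacra-1(10),4,11-triene-3,8,9-triol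
Conditions: Bu4NF, THF, rt
Reagents that add atoms: none
Why: Fluoride desilylation of the O8 silyl ether, done before any ester or epoxide is present so that basic fluoride can cause neither acyl migration nor transannular epoxide opening.

Step 19
Reactants: 27 diene diol
Product: 28 4,5-epoxy-9-O-(4-methoxybenzyl)germacra-1(10),11-diene-3,8,9-triol (1(10)Z; C3, C4, C5, C7, C8, C9 arranged as in 34)
Conditions: mCPBA (1.05 equiv), NaHCO3, CH2Cl2, −20 to 0 °C
Reagents that add atoms: 3-chloroperbenzoic acid, O=C(OO)c1cccc(Cl)c1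
Why: Hydroxyl-directed peracid epoxidation; the C4=C5 plane stands perpendicular to the ring so only its outer face is open, and the (3S)-hydroxyl reaches the O–C3–C4=C5 dihedral near 130° needed for hydrogen-bonded delivery only in the conformer with C15 on the isopropenyl face, which leads to the epoxide configuration of 34 (4S,5R there), while the strained E olefin should react before the Z olefin and the isopropenyl group.

Step 20
Reactants: 28 epoxy diol; 29 angelic acid ((2Z)-2-methylbut-2-enoic acid)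
Product: 31 3,8-di-O-angeloyl-4,5-epoxy-9-O-(4-methoxybenzyl)germacra-1(10),11-diene-3,8,9-triol, via mixed trichlorobenzoic anhydride 30 (not isolated)
Conditions: 29, 2,4,6-Cl3C6H2COCl, Et3N, toluene, rt; then 28, toluene, 70 °C
Reagents that add atoms: 2,4,6-trichlorobenzoyl chloride, O=C(Cl)c1c(Cl)cc(Cl)cc1Cl (its atoms appear in 30 only)
Why: Yamaguchi-type esterification through the mixed anhydride acylates O3 and O8 in one operation; leaving out a nucleophilic catalyst is the known way to avoid Z to E isomerisation of the angeloyl group.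

Step 21
Reactants: 31 bis-angelate PMB ether
Product: 32 3,8-di-O-angeloyl-4,5-epoxygermacra-1(10),11-diene-3,8,9-triol
Conditions: DDQ, CH2Cl2/pH 7 buffer, 0 °C
Reagents that add atoms: none
Why: Oxidative PMB cleavage (hydride abstraction by DDQ, then hydrolysis of the oxocarbenium ion) frees O9 under neutral conditions in which the esters, the epoxide and the olefins should survive and no acyl migration from O8 is expected.

Step 22
Reactants: 32 C9 allylic alcohol
Product: 33 3,8-di-O-angeloyl-1,10:4,5-diepoxygermacr-11-ene-3,8,9-triol (all stereocenters arranged as in 34)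
Conditions: mCPBA (1.2 equiv), NaHCO3, CH2Cl2, 0 °C
Reagents that add atoms: 3-chloroperbenzoic acid, O=C(OO)c1cccc(Cl)c1
Why: Hydroxyl-directed peracid epoxidation of the Z allylic alcohol; A(1,3) strain between the C9 substituents and C2 holds H9 in the olefin plane with ring carbon C8 on one face and the hydroxyl on the open face, so hydrogen-bonded delivery syn to O9 gives the threo cis-epoxide of 34 (1S,10S there), and the isopropenyl olefin and the electron-poor angelates react more slowly.

Step 23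
Reactants: 33 diepoxy alcohol
Product: 34 target, (1S,3S,4S,5R,7R,8S,9S,10S)-9-O-acetyl-3,8-di-O-angeloyl-1,10:4,5-diepoxygermacr-11-ene-3,8,9-triol (CNP0220329.2)
Conditions: Ac2O, pyridine, DMAP (cat.), CH2Cl2, rt
Reagents that add atoms: acetic anhydride, CC(=O)OC(C)=O
Why: DMAP-catalysed acyl transfer acetylates the one remaining, hindered secondary alcohol O9 without touching the epoxides or angelates.

**Compound list**

1 | (3-bromopropoxy)(tert-butyl)dimethylsilane | BrCCCO[Si](C)(C)C(C)(C)C | starting material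
2 | [3-(tert-butyldimethylsilyloxy)propyl]triphenylphosphonium bromide | CC(C)(C)[Si](C)(C)OCCC[P+](c1ccccc1)(c1ccccc1)c1ccccc1.[Br-] | intermediate
3 | methyl (2S)-2,3-dihydroxypropanoate (methyl (S)-glycerate) | COC(=O)[C@@H](O)CO | starting material
4 | methyl (4S)-2-(4-methoxyphenyl)-1,3-dioxolane-4-carboxylate (acetal carbon as epimer mixture) | COC(=O)[C@@H]1COC(c2ccc(OC)cc2)O1 | intermediate
5 | (4S)-N-methoxy-2-(4-methoxyphenyl)-N-methyl-1,3-dioxolane-4-carboxamide | CON(C)C(=O)[C@@H]1COC(c2ccc(OC)cc2)O1 | intermediate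
6 | 1-[(4S)-2-(4-methoxyphenyl)-1,3-dioxolan-4-yl]ethan-1-one | CC(=O)[C@@H]1COC(c2ccc(OC)cc2)O1 | intermediate
7 | [3-(tert-butyldimethylsilyloxy)propylidene]triphenylphosphorane | CC(C)(C)[Si](C)(C)OCCC=P(c1ccccc1)(c1ccccc1)c1ccccc1 | intermediate
8 | (4R)-4-[(2Z)-5-(tert-butyldimethylsilyloxy)pent-2-en-2-yl]-2-(4-methoxyphenyl)-1,3-dioxolane | C/C(=C/CCO[Si](C)(C)C(C)(C)C)[C@@H]1COC(c2ccc(OC)cc2)O1 | intermediate
9 | (2R,3Z)-6-(tert-butyldimethylsilyloxy)-2-[(4-methoxybenzyl)oxy]-3-methylhex-3-en-1-ol | OC[C@H](OCc1ccc(OC)cc1)/C(C)=C\CCO[Si](C)(C)C(C)(C)C | intermediate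
10 | (2R,3Z)-6-(tert-butyldimethylsilyloxy)-2-[(4-methoxybenzyl)oxy]-3-methylhex-3-enal | O=C[C@H](OCc1ccc(OC)cc1)/C(C)=C\CCO[Si](C)(C)C(C)(C)C | intermediate
11 | hex-4-ynoic acid | CC#CCCC(=O)O | starting material
12 | (4S)-4-benzyl-1,3-oxazolidin-2-one | O=C1N[C@@H](Cc2ccccc2)CO1 | starting material
13 | hex-4-ynoic pivalic anhydride | CC#CCCC(=O)OC(=O)C(C)(C)C | intermediate
14 | (4S)-4-benzyl-3-(hex-4-ynoyl)-1,3-oxazolidin-2-one | CC#CCCC(=O)N1[C@@H](Cc2ccccc2)COC1=O | intermediate
15 | (Z)-dibutylboron enolate of 14 | CC#CC/C=C(\OB(CCCC)CCCC)N1[C@@H](Cc2ccccc2)COC1=O | intermediate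
16 | (4S)-4-benzyl-3-[(2S,3S,4R,5Z)-2-(but-2-yn-1-yl)-8-(tert-butyldimethylsilyloxy)-3-hydroxy-4-[(4-methoxybenzyl)oxy]-5-methyloct-5-enoyl]-1,3-oxazolidin-2-one | CC#CC[C@H](C(=O)N1[C@@H](Cc2ccccc2)COC1=O)[C@H](O)[C@H](OCc1ccc(OC)cc1)/C(C)=C\CCO[Si](C)(C)C(C)(C)C | intermediate
17 | (2S,3S,4R,5Z)-2-(but-2-yn-1-yl)-8-(tert-butyldimethylsilyloxy)-3-hydroxy-N-methoxy-4-[(4-methoxybenzyl)oxy]-N,5-dimethyloct-5-enamide | CC#CC[C@H](C(=O)N(C)OC)[C@H](O)[C@H](OCc1ccc(OC)cc1)/C(C)=C\CCO[Si](C)(C)C(C)(C)C | intermediate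
18 | (2S,3S,4R,5Z)-2-(but-2-yn-1-yl)-3,8-bis(tert-butyldimethylsilyloxy)-N-methoxy-4-[(4-methoxybenzyl)oxy]-N,5-dimethyloct-5-enamide | CC#CC[C@H](C(=O)N(C)OC)[C@H](O[Si](C)(C)C(C)(C)C)[C@H](OCc1ccc(OC)cc1)/C(C)=C\CCO[Si](C)(C)C(C)(C)C | intermediate
19 | (3S,4S,5R,6Z)-3-(but-2-yn-1-yl)-4,9-bis(tert-butyldimethylsilyloxy)-5-[(4-methoxybenzyl)oxy]-6-methylnon-6-en-2-one | CC#CC[C@H](C(C)=O)[C@H](O[Si](C)(C)C(C)(C)C)[C@H](OCc1ccc(OC)cc1)/C(C)=C\CCO[Si](C)(C)C(C)(C)C | intermediate
20 | tert-butyl{[(3Z,5R,6S,7R)-6-(tert-butyldimethylsilyloxy)-5-[(4-methoxybenzyl)oxy]-4-methyl-7-(prop-1-en-2-yl)undec-3-en-9-yn-1-yl]oxy}dimethylsilane | CC#CC[C@H](C(C)=C)[C@H](O[Si](C)(C)C(C)(C)C)[C@H](OCc1ccc(OC)cc1)/C(C)=C\CCO[Si](C)(C)C(C)(C)C | intermediate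
21 | (3Z,5R,6S,7R)-6-(tert-butyldimethylsilyloxy)-5-[(4-methoxybenzyl)oxy]-4-methyl-7-(prop-1-en-2-yl)undec-3-en-9-yn-1-ol | CC#CC[C@H](C(C)=C)[C@H](O[Si](C)(C)C(C)(C)C)[C@H](OCc1ccc(OC)cc1)/C(C)=C\CCO | intermediate
22 | (3Z,5R,6S,7R)-6-(tert-butyldimethylsilyloxy)-5-[(4-methoxybenzyl)oxy]-4-methyl-7-(prop-1-en-2-yl)undec-3-en-9-ynal | CC#CC[C@H](C(C)=C)[C@H](O[Si](C)(C)C(C)(C)C)[C@H](OCc1ccc(OC)cc1)/C(C)=C\CC=O | intermediate
23 | (1(10)Z,4E,7R,8S,9R)-8-O-(tert-butyldimethylsilyl)-9-O-(4-methoxybenzyl)-3-O-(triethylsilyl)germacra-1(10),4,11-triene-3,8,9-triol (C3 epimer mixture) | C=C(C)[C@H]1C/C=C(C)/C(O[Si](CC)(CC)CC)C/C=C(C)\[C@@H](OCc2ccc(OC)cc2)[C@H]1O[Si](C)(C)C(C)(C)C | intermediate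
24 | (1(10)Z,4E,7R,8S,9R)-8-O-(tert-butyldimethylsilyl)-9-O-(4-methoxybenzyl)germacra-1(10),4,11-triene-3,8,9-triol (C3 epimer mixture) | C=C(C)[C@H]1C/C=C(C)/C(O)C/C=C(C)\[C@@H](OCc2ccc(OC)cc2)[C@H]1O[Si](C)(C)C(C)(C)C | intermediate
25 | (1(10)Z,4E,7R,8S,9R)-8-(tert-butyldimethylsilyloxy)-9-[(4-methoxybenzyl)oxy]germacra-1(10),4,11-trien-3-one | C=C(C)[C@H]1C/C=C(C)/C(=O)C/C=C(C)\[C@@H](OCc2ccc(OC)cc2)[C@H]1O[Si](C)(C)C(C)(C)C | intermediate
26 | (1(10)Z,4E,3S,7R,8S,9R)-8-O-(tert-butyldimethylsilyl)-9-O-(4-methoxybenzyl)germacra-1(10),4,11-triene-3,8,9-triol | C=C(C)[C@H]1C/C=C(C)/[C@@H](O)C/C=C(C)\[C@@H](OCc2ccc(OC)cc2)[C@H]1O[Si](C)(C)C(C)(C)C | intermediate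
27 | (1(10)Z,4E,3S,7R,8S,9R)-9-O-(4-methoxybenzyl)germacra-1(10),4,11-triene-3,8,9-triol | C=C(C)[C@H]1C/C=C(C)/[C@@H](O)C/C=C(C)\[C@@H](OCc2ccc(OC)cc2)[C@H]1O | intermediate
28 | 4,5-epoxy-9-O-(4-methoxybenzyl)germacra-1(10),11-diene-3,8,9-triol (1(10)Z; stereocenters arranged as in 34) | C=C(C)[C@H]1C[C@H]2O[C@]2(C)[C@@H](O)C/C=C(C)\[C@@H](OCc3ccc(OC)cc3)[C@H]1O | intermediate
29 | angelic acid, (2Z)-2-methylbut-2-enoic acid | C/C=C(/C)C(=O)O | starting material
30 | (2Z)-2-methylbut-2-enoic 2,4,6-trichlorobenzoic anhydride | C/C=C(/C)C(=O)OC(=O)c1c(Cl)cc(Cl)cc1Cl | intermediate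
31 | 3,8-di-O-angeloyl-4,5-epoxy-9-O-(4-methoxybenzyl)germacra-1(10),11-diene-3,8,9-triol (1(10)Z; stereocenters arranged as in 34) | C=C(C)[C@H]1C[C@H]2O[C@]2(C)[C@@H](OC(=O)/C(C)=C\C)C/C=C(C)\[C@@H](OCc3ccc(OC)cc3)[C@H]1OC(=O)/C(C)=C\C | intermediate
32 | 3,8-di-O-angeloyl-4,5-epoxygermacra-1(10),11-diene-3,8,9-triol (1(10)Z; stereocenters arranged as in 34) | C=C(C)[C@H]1C[C@H]2O[C@]2(C)[C@@H](OC(=O)/C(C)=C\C)C/C=C(C)\[C@@H](O)[C@H]1OC(=O)/C(C)=C\C | intermediate
33 | 3,8-di-O-angeloyl-1,10:4,5-diepoxygermacr-11-ene-3,8,9-triol (stereocenters arranged as in 34) | C=C(C)[C@H]1C[C@H]2O[C@]2(C)[C@@H](OC(=O)/C(C)=C\C)C[C@@H]2O[C@]2(C)[C@@H](O)[C@H]1OC(=O)/C(C)=C\C | intermediate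
34 | (1S,3S,4S,5R,7R,8S,9S,10S)-9-O-acetyl-3,8-di-O-angeloyl-1,10:4,5-diepoxygermacr-11-ene-3,8,9-triol (CNP0220329.2) | C=C(C)[C@H]1C[C@H]2O[C@]2(C)[C@@H](OC(=O)/C(C)=C\C)C[C@@H]2O[C@]2(C)[C@@H](OC(C)=O)[C@H]1OC(=O)/C(C)=C\C | target

**Totals**

Total step count: 23.
Longest linear sequence: 21 steps (3 to 34; steps 2–6 and 8–23). Steps 1 and 7 are side branches.

**Steps most likely to fail**

Step 15. The ring closure may fail through C–C bond formation at C5 (nine-membered ring with an exocyclic ethylidene), through oligomerisation at the concentrations needed for turnover, or through slow oxidative cyclisation caused by transannular strain. The fallback is a Nozaki–Hiyama–Kishi macrocyclisation that sets out from 20 and comes back at 24. Hydrozirconation of the methyl alkyne of 20 with Cp2Zr(H)Cl (zirconium settling on the methyl-bearing carbon C4) followed by iodinolysis should give the (E)-vinyl iodide F1. Selective cleavage of the primary silyl ether with HF·pyridine should give the iodo alcohol F2, and Dess–Martin oxidation the iodo aldehyde F3. Treatment of F3 with CrCl2 and catalytic NiCl2 in DMSO at high dilution should then form the C3–C4 bond by addition of the vinylchromium species to the aldehyde and give 24.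

Step 19. The epoxidation may fail through poor facial selectivity, if the olefin reacts through the ring conformer with the C4=C5 unit flipped, or through competing epoxidation of the C1=C10 olefin. The fallback sets out from 25 and comes back at 31. Reduction of 25 with the (S)-configured oxazaborolidine and catecholborane should give the (3R)-alcohol F4. Epoxidation with VO(acac)2 and tBuOOH, which needs the small O–C–C=C dihedral that the (3R)-hydroxyl has in the same ring conformer and is erythro-selective for 2-methylallylic alcohols, should give the (3R)-epoxy alcohol F5 carrying the 4,5-epoxide of 34. Mitsunobu esterification with angelic acid 29 (PPh3, diisopropyl azodicarboxylate) inverts C3 and should give the (3S)-angelate F6. Bu4NF then frees O8 to give the hydroxy ester F7, and acylation of F7 with the mixed anhydride 30 gives 31.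

Step 20. The double acylation may fail through Z to E isomerisation of the angeloyl group during activation or through incomplete acylation of the hindered O8. The fallback sets out from 28 and comes back at 31. Acylation of both hydroxyls with 2-[bis(2,2,2-trifluoroethoxy)phosphoryl]propanoic acid (carbodiimide, DMAP) should give the bis(phosphonopropanoate) F8. A twofold Still–Gennari olefination of F8 with acetaldehyde (KN(SiMe3)2, 18-crown-6, THF, −78 °C) then builds both (Z)-2-methylbut-2-enoates on the substrate and gives 31.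

**Further compounds**

F1 | step 15 | (E)-vinyl iodide from 20 (C5H=C4(I)–CH3 in place of the alkyne; iodine trans to C6) | C/C(I)=C\C[C@H](C(C)=C)[C@H](O[Si](C)(C)C(C)(C)C)[C@H](OCc1ccc(OC)cc1)/C(C)=C\CCO[Si](C)(C)C(C)(C)C
F2 | step 15 | iodo alcohol (F1 with the primary silyl ether cleaved) | C/C(I)=C\C[C@H](C(C)=C)[C@H](O[Si](C)(C)C(C)(C)C)[C@H](OCc1ccc(OC)cc1)/C(C)=C\CCO
F3 | step 15 | iodo aldehyde (F2 oxidised at C3) | C/C(I)=C\C[C@H](C(C)=C)[C@H](O[Si](C)(C)C(C)(C)C)[C@H](OCc1ccc(OC)cc1)/C(C)=C\CC=O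
F4 | step 19 | (3R)-epimer of 26 | C=C(C)[C@H]1C/C=C(C)/[C@H](O)C/C=C(C)\[C@@H](OCc2ccc(OC)cc2)[C@H]1O[Si](C)(C)C(C)(C)C
F5 | step 19 | (3R)-4,5-epoxy alcohol with O8 silyl ether (epoxide arranged as in 34) | C=C(C)[C@H]1C[C@H]2O[C@]2(C)[C@H](O)C/C=C(C)\[C@@H](OCc3ccc(OC)cc3)[C@H]1O[Si](C)(C)C(C)(C)C
F6 | step 19 | (3S)-3-O-angeloyl-4,5-epoxide with O8 silyl ether and O9 PMB ether | C=C(C)[C@H]1C[C@H]2O[C@]2(C)[C@@H](OC(=O)/C(C)=C\C)C/C=C(C)\[C@@H](OCc3ccc(OC)cc3)[C@H]1O[Si](C)(C)C(C)(C)C
F7 | step 19 | (3S)-3-O-angeloyl-4,5-epoxide with free O8 hydroxyl and O9 PMB ether | C=C(C)[C@H]1C[C@H]2O[C@]2(C)[C@@H](OC(=O)/C(C)=C\C)C/C=C(C)\[C@@H](OCc3ccc(OC)cc3)[C@H]1O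
F8 | step 20 | 3,8-bis{2-[bis(2,2,2-trifluoroethoxy)phosphoryl]propanoate} of 28 | C=C(C)[C@H]1C[C@H]2O[C@]2(C)[C@@H](OC(=O)C(C)P(=O)(OCC(F)(F)F)OCC(F)(F)F)C/C=C(C)\[C@@H](OCc3ccc(OC)cc3)[C@H]1OC(=O)C(C)P(=O)(OCC(F)(F)F)OCC(F)(F)F
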